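The route rests on disconnecting the C6–C7 bond shared by the cyclohexane and the trans-fused α-methylene-γ-lactone (O–C6–C7–C11(=C13)–C12). These two carbons have like polarity: C6 is an aldehyde carbon and C7 the β-carbon of an acrylate. One SmI2 operation joins them reductively, closes the carbocycle, expels the C13 acetate to unveil the exocyclic methylene and lactonises, setting C6 and C7. The precursor is an acyclic C6 aldehyde with C5, C8 and C10 in place and an (E)-2-(acetoxymethyl)enoate at C7–C11. C8 comes from a glycidyl ether, C5/C10 from a reagent-controlled Ireland–Claisen rearrangement. Different silyl groups on O8 and O15 allow direct late acylation.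

Key step: step 17

Numbering: elemane numbering is used for all intermediates (C10 quaternary with the C14 methyl and the C1=C2 vinyl, C9, C8–O, C7, C6, C5, C4(=C3)–C15; lactone C11(=C13)–C12).
Abbreviations: TBS = tert-butyldimethylsilyl, TBDPS = tert-butyldiphenylsilyl, TES = triethylsilyl, PMB = 4-methoxybenzyl, Ar = 3,5-bis(trifluoromethyl)phenyl, DMP = Dess–Martin periodinane.
Assumption: the (4S,5S) antipode of the diazaborolidine in step 8 is taken as the one that exposes the enolate face leading to (5R,10R); if a first run shows the opposite sense, the (4R,5R) antipode is used with nothing else changed.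

Step 1
Reactants: 1 2-methylenepropane-1,3-diol
Product: 2 2-[(TBDPS-oxy)methyl]prop-2-en-1-ol
Conditions: NaH (1 equiv), THF, 0 °C; TBDPSCl (1 equiv), 0 °C → rt
Reagents that add atoms: tert-butyl(chloro)diphenylsilane, CC(C)(C)[Si](Cl)(c1ccccc1)c1ccccc1
Why: Silyl ether formation through the mono-sodium alkoxide of a symmetrical diol should stop at the mono-ether; no stereocenter is involved.

Step 2
Reactants: 2 2-[(TBDPS-oxy)methyl]prop-2-en-1-ol
Product: 3 {[2-(bromomethyl)prop-2-en-1-yl]oxy}(tert-butyl)diphenylsilane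
Conditions: CBr4, PPh3, CH2Cl2, 0 °C
Reagents that add atoms: carbon tetrabromide, BrC(Br)(Br)Br
Why: The Appel bromination is neutral and spares the silyl ether, and direct and allylically transposed substitution give the same bromide because the allyl unit is symmetrical.

Step 3
Reactants: 3 {[2-(bromomethyl)prop-2-en-1-yl]oxy}(tert-butyl)diphenylsilane
Product: 5 3-[(TBDPS-oxy)methyl]but-3-enoic acid, via allylzinc bromide 4 (not isolated)
Conditions: Zn, LiCl, THF, 0 °C → rt; CO2 (1 atm), rt; then 1 M HCl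
Reagents that add atoms: carbon dioxide, O=C=O
Why: Zinc insertion into the allylic bromide and carboxylation of the allylzinc reagent should give the β,γ-unsaturated acid directly, with no basic hydrolysis that could move the 1,1-disubstituted alkene into conjugation; both allyl termini lead to the same acid.

Step 4
Reactants: 6 (S)-2-[(PMB-oxy)methyl]oxirane
Product: 7 (S)-1-(PMB-oxy)pent-4-yn-2-ol
Conditions: LiC≡CH·H2NCH2CH2NH2, DMSO, 0 °C → rt; H2O
Reagents that add atoms: lithium acetylide–ethylenediamine, [Li+].[C-]#C.NCCN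
Why: SN2 opening of the epoxide at its CH2 terminus by the acetylide (alkynylation of a terminal epoxide) does not touch the stereocenter, which becomes C8 (S).

Step 5
Reactants: 7 (S)-1-(PMB-oxy)pent-4-yn-2-ol
Product: 8 (S)-tert-butyldimethyl{[1-(PMB-oxy)pent-4-yn-2-yl]oxy}silane
Conditions: TBSCl, imidazole, DMF, rt
Reagents that add atoms: tert-butyl(chloro)dimethylsilane, CC(C)(C)[Si](C)(C)Cl
Why: Silylation of the secondary alcohol protects O8 with a group that should survive every step up to the lactone and can later be removed in the presence of the TBDPS ether.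

Step 6
Reactants: 8 (S)-tert-butyldimethyl{[1-(PMB-oxy)pent-4-yn-2-yl]oxy}silane
Product: 11 (2E,5S)-3-methyl-6-(PMB-oxy)-5-(TBS-oxy)hex-2-en-1-ol, via alkenyldimethylalane 9 (not isolated), via lithium alkenylalanate 10 (not isolated)
Conditions: AlMe3, Cp2ZrCl2 (0.2 equiv), CH2Cl2, 0 °C → rt; n-BuLi, THF, −78 °C; (CH2O)n, −78 °C → rt
Reagents that add atoms: trimethylaluminium, C[Al](C)C; paraformaldehyde (formaldehyde), C=O
Why: Zirconium-catalysed syn-methylalumination of the terminal alkyne (Negishi carboalumination) puts CH3 on the internal carbon and aluminium on the terminus, and the alanate captures formaldehyde with retention, so the trisubstituted alkene should be E (C9 trans to C2).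

Step 7
Reactants: 11 (2E,5S)-3-methyl-6-(PMB-oxy)-5-(TBS-oxy)hex-2-en-1-ol; 5 3-[(TBDPS-oxy)methyl]but-3-enoic acid
Product: 12 (2E,5S)-3-methyl-6-(PMB-oxy)-5-(TBS-oxy)hex-2-en-1-yl 3-[(TBDPS-oxy)methyl]but-3-enoate
Conditions: DCC, DMAP (5 mol %), CH2Cl2, −20 → 0 °C
Reagents that add atoms: none
Why: Steglich esterification of the primary allylic alcohol at low temperature with little DMAP should keep the β,γ-alkene of the acid out of conjugation.

Step 8
Reactants: 12 (2E,5S)-3-methyl-6-(PMB-oxy)-5-(TBS-oxy)hex-2-en-1-yl 3-[(TBDPS-oxy)methyl]but-3-enoate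
Product: 15 (2R,3R,5S)-3-ethenyl-3-methyl-6-(PMB-oxy)-5-(TBS-oxy)-2-[3-(TBDPS-oxy)prop-1-en-2-yl]hexanoic acid, via boron enolate 13 (not isolated), via acyloxyborane 14 (not isolated)
Conditions: (4S,5S)-2-bromo-1,3-bis(ArSO2)-4,5-diphenyl-1,3,2-diazaborolidine (1.2 equiv), i-Pr2NEt, CH2Cl2, −78 → 4 °C; H2O
Reagents that add atoms: none
Why: Ireland–Claisen rearrangement in its boron-enolate form: soft enolisation should give the ketene acetal with the propenyl group cis to O–B, a chair transition state with that group and the C9 chain of the (E)-alkene both equatorial fixes the C5/C10 relationship, and the C2-symmetric sulfonamide ligand on boron, not the remote C8 center, selects the enolate face to give (5R,10R).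

Step 9
Reactants: 15 (2R,3R,5S)-3-ethenyl-3-methyl-6-(PMB-oxy)-5-(TBS-oxy)-2-[3-(TBDPS-oxy)prop-1-en-2-yl]hexanoic acid
Product: 16 (2R,3R,5S)-3-ethenyl-3-methyl-6-(PMB-oxy)-5-(TBS-oxy)-2-[3-(TBDPS-oxy)prop-1-en-2-yl]hexan-1-ol
Conditions: LiAlH4, THF, 0 °C → rt
Reagents that add atoms: none
Why: Hydride reduction of the acid to the primary C6 alcohol spares ethers and isolated alkenes, and the carboxylate is not enolised, so C5 should keep its configuration.

Step 10
Reactants: 16 (2R,3R,5S)-3-ethenyl-3-methyl-6-(PMB-oxy)-5-(TBS-oxy)-2-[3-(TBDPS-oxy)prop-1-en-2-yl]hexan-1-ol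
Product: 17 (2R,3R,5S)-3-ethenyl-3-methyl-6-(PMB-oxy)-5-(TBS-oxy)-2-[3-(TBDPS-oxy)prop-1-en-2-yl]-1-(TES-oxy)hexane
Conditions: TESCl, imidazole, CH2Cl2, 0 °C
Reagents that add atoms: chlorotriethylsilane, CC[Si](Cl)(CC)CC
Why: Silylation masks O6 with the most labile silyl group of the molecule, so that it can be taken off later without loss of the TBS or TBDPS ethers.

Step 11
Reactants: 17 (2R,3R,5S)-3-ethenyl-3-methyl-6-(PMB-oxy)-5-(TBS-oxy)-2-[3-(TBDPS-oxy)prop-1-en-2-yl]-1-(TES-oxy)hexane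
Product: 18 (2S,4R,5R)-4-ethenyl-4-methyl-2-(TBS-oxy)-5-[3-(TBDPS-oxy)prop-1-en-2-yl]-6-(TES-oxy)hexan-1-ol
Conditions: DDQ, CH2Cl2–pH 7 buffer, 0 °C
Reagents that add atoms: none
Why: Oxidative cleavage of the PMB ether by DDQ under buffered conditions should free only the C7 hydroxyl and leave the silyl ethers and the three alkenes alone, which is why a PMB and not a benzyl glycidyl ether is used.

Step 12
Reactants: 18 (2S,4R,5R)-4-ethenyl-4-methyl-2-(TBS-oxy)-5-[3-(TBDPS-oxy)prop-1-en-2-yl]-6-(TES-oxy)hexan-1-ol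
Product: 19 (2S,4R,5R)-4-ethenyl-4-methyl-2-(TBS-oxy)-5-[3-(TBDPS-oxy)prop-1-en-2-yl]-6-(TES-oxy)hexanal
Conditions: DMP, pyridine, CH2Cl2, 0 °C → rt
Reagents that add atoms: none
Why: Dess–Martin oxidation under buffered, non-basic conditions should give the α-silyloxy C7 aldehyde without epimerisation at C8.

Step 13
Reactants: 19 (2S,4R,5R)-4-ethenyl-4-methyl-2-(TBS-oxy)-5-[3-(TBDPS-oxy)prop-1-en-2-yl]-6-(TES-oxy)hexanal; 20 methyl acrylate
Product: 21 methyl (4S,6R,7R)-6-ethenyl-3-hydroxy-6-methyl-2-methylidene-4-(TBS-oxy)-7-[3-(TBDPS-oxy)prop-1-en-2-yl]-8-(TES-oxy)octanoate (both C3 epimers)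
Conditions: DABCO (1 equiv), methyl acrylate (excess), MeOH (2 equiv), rt
Reagents that add atoms: none
Why: Morita–Baylis–Hillman reaction: the DABCO–acrylate zwitterion adds to the activated α-silyloxy aldehyde to attach C11–C13 at C7; the new carbinol center forms as a mixture, which does not matter because C7 becomes sp2 in step 14.

Step 14
Reactants: 21 methyl (4S,6R,7R)-6-ethenyl-3-hydroxy-6-methyl-2-methylidene-4-(TBS-oxy)-7-[3-(TBDPS-oxy)prop-1-en-2-yl]-8-(TES-oxy)octanoate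
Product: 23 methyl (2E,4S,6R,7R)-2-(acetoxymethyl)-6-ethenyl-6-methyl-4-(TBS-oxy)-7-[3-(TBDPS-oxy)prop-1-en-2-yl]-8-(TES-oxy)oct-2-enoate, via secondary acetate 22 (not isolated)
Conditions: Ac2O, pyridine, DMAP (cat.), CH2Cl2, 0 °C; then DABCO (0.5 equiv), THF, 50 °C
Reagents that add atoms: acetic anhydride, CC(=O)OC(C)=O
Why: Acetylation followed by DABCO-catalysed allylic transposition of the Morita–Baylis–Hillman acetate (amine SN2′ addition, then return of acetate at C13) should give the thermodynamically preferred trisubstituted enoate with C8 trans to the ester, the E isomer.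

Step 15
Reactants: 23 methyl (2E,4S,6R,7R)-2-(acetoxymethyl)-6-ethenyl-6-methyl-4-(TBS-oxy)-7-[3-(TBDPS-oxy)prop-1-en-2-yl]-8-(TES-oxy)oct-2-enoate
Product: 24 methyl (2E,4S,6R,7R)-2-(acetoxymethyl)-6-ethenyl-8-hydroxy-6-methyl-4-(TBS-oxy)-7-[3-(TBDPS-oxy)prop-1-en-2-yl]oct-2-enoate
Conditions: PPTS, MeOH–CH2Cl2, 0 °C
Reagents that add atoms: none
Why: Mild acid methanolysis removes the primary TES ether much faster than the secondary TBS or the TBDPS ether and does not affect the acetate or the enoate.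

Step 16
Reactants: 24 methyl (2E,4S,6R,7R)-2-(acetoxymethyl)-6-ethenyl-8-hydroxy-6-methyl-4-(TBS-oxy)-7-[3-(TBDPS-oxy)prop-1-en-2-yl]oct-2-enoate
Product: 25 methyl (2E,4S,6R,7R)-2-(acetoxymethyl)-6-ethenyl-6-methyl-8-oxo-4-(TBS-oxy)-7-[3-(TBDPS-oxy)prop-1-en-2-yl]oct-2-enoate
Conditions: DMP, pyridine, CH2Cl2, 0 °C; used at once
Reagents that add atoms: none
Why: Dess–Martin oxidation is fast and non-basic, so the β,γ-unsaturated C6 aldehyde should form without epimerisation at C5 or migration of the C4=C3 alkene, provided it is not stored.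

Step 17
Reactants: 25 methyl (2E,4S,6R,7R)-2-(acetoxymethyl)-6-ethenyl-6-methyl-8-oxo-4-(TBS-oxy)-7-[3-(TBDPS-oxy)prop-1-en-2-yl]oct-2-enoate
Product: 27 (3aS,4S,6R,7R,7aR)-6-ethenyl-6-methyl-3-methylidene-4-(TBS-oxy)-7-[3-(TBDPS-oxy)prop-1-en-2-yl]hexahydro-1-benzofuran-2(3H)-one, via samarium alkoxide 26 (not isolated)
Conditions: SmI2 (0.1 M in THF, 2.5 equiv), THF, −78 °C → rt; aq. NH4Cl
Reagents that add atoms: none
Why: Divalent samarium reduces the C6 aldehyde to a ketyl that adds to C7, a second electron turns the C11 radical into a trivalent-samarium enolate, and this enolate expels the C13 acetate (E1cB) to leave C11=C13. The closest known reaction type is the SmI2 aldehyde–enoate ketyl–olefin cyclisation that ends in a γ-lactone, merged with the known ketyl–olefin cyclisation/β-elimination sequence for acceptors carrying an allylic leaving group. The cyclohexane closes by 6-exo-trig radical addition and the lactone by 5-exo-trig acyl substitution of the C6 samarium alkoxide on the C12 methyl ester. C6 and C7 are set in a chair transition state in which the C8 silyloxy group and the C5 propenyl group are equatorial, the bulky samarium-bound oxygen is equatorial and the enoate lies anti to it, so O6 and C11 end trans to each other and to their ring neighbours. The step needs the aldehyde to be reduced before the enoate, which is secured because SmI2 in THF without HMPA or a proton source reduces aldehydes far more readily, so no carbanion appears at C7 next to O8 and the silyloxy group is not eliminated.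

Step 18
Reactants: 27 (3aS,4S,6R,7R,7aR)-6-ethenyl-6-methyl-3-methylidene-4-(TBS-oxy)-7-[3-(TBDPS-oxy)prop-1-en-2-yl]hexahydro-1-benzofuran-2(3H)-one
Product: 28 (3aR,4S,6R,7R,7aR)-6-ethenyl-4-hydroxy-6-methyl-3-methylidene-7-[3-(TBDPS-oxy)prop-1-en-2-yl]hexahydro-1-benzofuran-2(3H)-one
Conditions: camphorsulfonic acid, MeOH–CH2Cl2, 0 °C → rt
Reagents that add atoms: none
Why: Acid-catalysed methanolysis cleaves a TBS ether far faster than a TBDPS ether, so only O8 should be freed, and the α-methylene lactone does not add methanol without base.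

Step 19
Reactants: 29 methyl (R)-3-hydroxy-2-methylpropanoate
Product: 30 methyl (R)-2-methyl-3-(TBS-oxy)propanoate
Conditions: TBSCl, imidazole, DMF, rt
Reagents that add atoms: tert-butyl(chloro)dimethylsilane, CC(C)(C)[Si](C)(C)Cl
Why: Silylation of the primary alcohol blocks self-acylation in step 21 and does not touch the α-stereocenter.

Step 20
Reactants: 30 methyl (R)-2-methyl-3-(TBS-oxy)propanoate
Product: 31 (R)-2-methyl-3-(TBS-oxy)propanoic acid
Conditions: LiOH, THF–H2O, 0 °C → rt; 1 M HCl to pH 3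
Reagents that add atoms: lithium hydroxide, [Li+].[OH-]
Why: Saponification with LiOH at low temperature should give the acid without epimerisation of the α-methyl center or loss of the silyl ether.

Step 21
Reactants: 28 (3aR,4S,6R,7R,7aR)-6-ethenyl-4-hydroxy-6-methyl-3-methylidene-7-[3-(TBDPS-oxy)prop-1-en-2-yl]hexahydro-1-benzofuran-2(3H)-one; 31 (R)-2-methyl-3-(TBS-oxy)propanoic acid
Product: 32 (3aR,4S,6R,7R,7aR)-6-ethenyl-6-methyl-3-methylidene-2-oxo-7-[3-(TBDPS-oxy)prop-1-en-2-yl]octahydro-1-benzofuran-4-yl (2R)-2-methyl-3-(TBS-oxy)propanoate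
Conditions: DCC, DMAP, CH2Cl2, 0 °C → rt
Reagents that add atoms: none
Why: Steglich esterification acylates the only free hydroxyl (equatorial O8) under conditions that do not epimerise a simple α-methyl acid.

Step 22
Reactants: 32 (3aR,4S,6R,7R,7aR)-6-ethenyl-6-methyl-3-methylidene-2-oxo-7-[3-(TBDPS-oxy)prop-1-en-2-yl]octahydro-1-benzofuran-4-yl (2R)-2-methyl-3-(TBS-oxy)propanoate
Product: 33 (3aR,4S,6R,7R,7aR)-6-ethenyl-7-(3-hydroxyprop-1-en-2-yl)-6-methyl-3-methylidene-2-oxooctahydro-1-benzofuran-4-yl (2R)-3-hydroxy-2-methylpropanoate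
Conditions: HF·pyridine, pyridine, THF, 0 °C → rt
Reagents that add atoms: none
Why: Buffered HF·pyridine removes both primary silyl ethers without base, so acyl migration, ester cleavage and conjugate addition to the methylene lactone are not expected.

Compound list
1 | 2-methylenepropane-1,3-diol | C=C(CO)CO | starting material
2 | 2-[(TBDPS-oxy)methyl]prop-2-en-1-ol | C=C(CO)CO[Si](c1ccccc1)(c1ccccc1)C(C)(C)C | intermediate
3 | {[2-(bromomethyl)prop-2-en-1-yl]oxy}(tert-butyl)diphenylsilane | C=C(CBr)CO[Si](c1ccccc1)(c1ccccc1)C(C)(C)C | intermediate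
4 | {2-[(TBDPS-oxy)methyl]prop-2-en-1-yl}zinc bromide | C=C(C[Zn]Br)CO[Si](c1ccccc1)(c1ccccc1)C(C)(C)C | intermediate (not isolated)
5 | 3-[(TBDPS-oxy)methyl]but-3-enoic acid | OC(=O)CC(=C)CO[Si](c1ccccc1)(c1ccccc1)C(C)(C)C | intermediate
6 | (S)-2-[(PMB-oxy)methyl]oxirane ((S)-4-methoxybenzyl glycidyl ether) | C1O[C@@H]1COCc1ccc(OC)cc1 | starting material
7 | (S)-1-(PMB-oxy)pent-4-yn-2-ol | C#CC[C@H](O)COCc1ccc(OC)cc1 | intermediate
8 | (S)-tert-butyldimethyl{[1-(PMB-oxy)pent-4-yn-2-yl]oxy}silane | C#CC[C@H](O[Si](C)(C)C(C)(C)C)COCc1ccc(OC)cc1 | intermediate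
9 | dimethyl[(1E,4S)-2-methyl-5-(PMB-oxy)-4-(TBS-oxy)pent-1-en-1-yl]alane | C[Al](C)/C=C(\C)C[C@H](O[Si](C)(C)C(C)(C)C)COCc1ccc(OC)cc1 | intermediate (not isolated)
10 | lithium butyl(dimethyl)[(1E,4S)-2-methyl-5-(PMB-oxy)-4-(TBS-oxy)pent-1-en-1-yl]alanate | [Li+].CCCC[Al-](C)(C)/C=C(\C)C[C@H](O[Si](C)(C)C(C)(C)C)COCc1ccc(OC)cc1 | intermediate (not isolated)
11 | (2E,5S)-3-methyl-6-(PMB-oxy)-5-(TBS-oxy)hex-2-en-1-ol | OC/C=C(\C)C[C@H](O[Si](C)(C)C(C)(C)C)COCc1ccc(OC)cc1 | intermediate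
12 | (2E,5S)-3-methyl-6-(PMB-oxy)-5-(TBS-oxy)hex-2-en-1-yl 3-[(TBDPS-oxy)methyl]but-3-enoate | C=C(CC(=O)OC/C=C(\C)C[C@H](O[Si](C)(C)C(C)(C)C)COCc1ccc(OC)cc1)CO[Si](c1ccccc1)(c1ccccc1)C(C)(C)C | intermediate
13 | boron enolate of 12: ketene acetal with the propenyl group cis to O–B, boron carried in the (4S,5S)-1,3-bis(ArSO2)-4,5-diphenyl-1,3,2-diazaborolidine ring | C=C(CO[Si](c1ccccc1)(c1ccccc1)C(C)(C)C)/C=C(\OB1N(S(=O)(=O)c2cc(C(F)(F)F)cc(C(F)(F)F)c2)[C@@H](c2ccccc2)[C@H](c2ccccc2)N1S(=O)(=O)c1cc(C(F)(F)F)cc(C(F)(F)F)c1)OC/C=C(\C)C[C@H](O[Si](C)(C)C(C)(C)C)COCc1ccc(OC)cc1 | intermediate (not isolated)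
14 | acyloxyborane: mixed anhydride of acid 15 with the (4S,5S)-diazaborolidin-2-ol | C=C[C@@](C)(C[C@H](O[Si](C)(C)C(C)(C)C)COCc1ccc(OC)cc1)[C@@H](C(=O)OB1N(S(=O)(=O)c2cc(C(F)(F)F)cc(C(F)(F)F)c2)[C@@H](c2ccccc2)[C@H](c2ccccc2)N1S(=O)(=O)c1cc(C(F)(F)F)cc(C(F)(F)F)c1)C(=C)CO[Si](c1ccccc1)(c1ccccc1)C(C)(C)C | intermediate (not isolated)
15 | (2R,3R,5S)-3-ethenyl-3-methyl-6-(PMB-oxy)-5-(TBS-oxy)-2-[3-(TBDPS-oxy)prop-1-en-2-yl]hexanoic acid | C=C[C@@](C)(C[C@H](O[Si](C)(C)C(C)(C)C)COCc1ccc(OC)cc1)[C@@H](C(=O)O)C(=C)CO[Si](c1ccccc1)(c1ccccc1)C(C)(C)C | intermediate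
16 | (2R,3R,5S)-3-ethenyl-3-methyl-6-(PMB-oxy)-5-(TBS-oxy)-2-[3-(TBDPS-oxy)prop-1-en-2-yl]hexan-1-ol | C=C[C@@](C)(C[C@H](O[Si](C)(C)C(C)(C)C)COCc1ccc(OC)cc1)[C@@H](CO)C(=C)CO[Si](c1ccccc1)(c1ccccc1)C(C)(C)C | intermediate
17 | (2R,3R,5S)-3-ethenyl-3-methyl-6-(PMB-oxy)-5-(TBS-oxy)-2-[3-(TBDPS-oxy)prop-1-en-2-yl]-1-(TES-oxy)hexane | C=C[C@@](C)(C[C@H](O[Si](C)(C)C(C)(C)C)COCc1ccc(OC)cc1)[C@@H](CO[Si](CC)(CC)CC)C(=C)CO[Si](c1ccccc1)(c1ccccc1)C(C)(C)C | intermediate
18 | (2S,4R,5R)-4-ethenyl-4-methyl-2-(TBS-oxy)-5-[3-(TBDPS-oxy)prop-1-en-2-yl]-6-(TES-oxy)hexan-1-ol | C=C[C@@](C)(C[C@H](O[Si](C)(C)C(C)(C)C)CO)[C@@H](CO[Si](CC)(CC)CC)C(=C)CO[Si](c1ccccc1)(c1ccccc1)C(C)(C)C | intermediate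
19 | (2S,4R,5R)-4-ethenyl-4-methyl-2-(TBS-oxy)-5-[3-(TBDPS-oxy)prop-1-en-2-yl]-6-(TES-oxy)hexanal | C=C[C@@](C)(C[C@H](O[Si](C)(C)C(C)(C)C)C=O)[C@@H](CO[Si](CC)(CC)CC)C(=C)CO[Si](c1ccccc1)(c1ccccc1)C(C)(C)C | intermediate
20 | methyl acrylate | C=CC(=O)OC | starting material
21 | methyl (4S,6R,7R)-6-ethenyl-3-hydroxy-6-methyl-2-methylidene-4-(TBS-oxy)-7-[3-(TBDPS-oxy)prop-1-en-2-yl]-8-(TES-oxy)octanoate, both C3 epimers | C=C[C@@](C)(C[C@H](O[Si](C)(C)C(C)(C)C)C(O)C(=C)C(=O)OC)[C@@H](CO[Si](CC)(CC)CC)C(=C)CO[Si](c1ccccc1)(c1ccccc1)C(C)(C)C | intermediate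
22 | 3-O-acetate of 21, both C3 epimers | C=C[C@@](C)(C[C@H](O[Si](C)(C)C(C)(C)C)C(OC(C)=O)C(=C)C(=O)OC)[C@@H](CO[Si](CC)(CC)CC)C(=C)CO[Si](c1ccccc1)(c1ccccc1)C(C)(C)C | intermediate (not isolated)
23 | methyl (2E,4S,6R,7R)-2-(acetoxymethyl)-6-ethenyl-6-methyl-4-(TBS-oxy)-7-[3-(TBDPS-oxy)prop-1-en-2-yl]-8-(TES-oxy)oct-2-enoate | C=C[C@@](C)(C[C@H](O[Si](C)(C)C(C)(C)C)/C=C(\COC(C)=O)C(=O)OC)[C@@H](CO[Si](CC)(CC)CC)C(=C)CO[Si](c1ccccc1)(c1ccccc1)C(C)(C)C | intermediate
24 | methyl (2E,4S,6R,7R)-2-(acetoxymethyl)-6-ethenyl-8-hydroxy-6-methyl-4-(TBS-oxy)-7-[3-(TBDPS-oxy)prop-1-en-2-yl]oct-2-enoate | C=C[C@@](C)(C[C@H](O[Si](C)(C)C(C)(C)C)/C=C(\COC(C)=O)C(=O)OC)[C@@H](CO)C(=C)CO[Si](c1ccccc1)(c1ccccc1)C(C)(C)C | intermediate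
25 | methyl (2E,4S,6R,7R)-2-(acetoxymethyl)-6-ethenyl-6-methyl-8-oxo-4-(TBS-oxy)-7-[3-(TBDPS-oxy)prop-1-en-2-yl]oct-2-enoate (key-step precursor; elemane 5R,8S,10R) | C=C[C@@](C)(C[C@H](O[Si](C)(C)C(C)(C)C)/C=C(\COC(C)=O)C(=O)OC)[C@@H](C=O)C(=C)CO[Si](c1ccccc1)(c1ccccc1)C(C)(C)C | intermediate
26 | diiodosamarium alkoxide (trivalent samarium on O6) of the cyclised hydroxy α-methylene methyl ester; ring configuration as in 27 | C=C[C@@]1(C)C[C@H](O[Si](C)(C)C(C)(C)C)[C@@H](C(=C)C(=O)OC)[C@H](O[Sm](I)I)[C@H]1C(=C)CO[Si](c1ccccc1)(c1ccccc1)C(C)(C)C | intermediate (not isolated)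
27 | (3aS,4S,6R,7R,7aR)-6-ethenyl-6-methyl-3-methylidene-4-(TBS-oxy)-7-[3-(TBDPS-oxy)prop-1-en-2-yl]hexahydro-1-benzofuran-2(3H)-one (key-step product; trans-fused lactone) | C=C[C@@]1(C)C[C@H](O[Si](C)(C)C(C)(C)C)[C@H]2C(=C)C(=O)O[C@@H]2[C@H]1C(=C)CO[Si](c1ccccc1)(c1ccccc1)C(C)(C)C | intermediate
28 | (3aR,4S,6R,7R,7aR)-6-ethenyl-4-hydroxy-6-methyl-3-methylidene-7-[3-(TBDPS-oxy)prop-1-en-2-yl]hexahydro-1-benzofuran-2(3H)-one | C=C[C@@]1(C)C[C@H](O)[C@H]2C(=C)C(=O)O[C@@H]2[C@H]1C(=C)CO[Si](c1ccccc1)(c1ccccc1)C(C)(C)C | intermediate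
29 | methyl (R)-3-hydroxy-2-methylpropanoate | COC(=O)[C@H](C)CO | starting material
30 | methyl (R)-2-methyl-3-(TBS-oxy)propanoate | COC(=O)[C@H](C)CO[Si](C)(C)C(C)(C)C | intermediate
31 | (R)-2-methyl-3-(TBS-oxy)propanoic acid | OC(=O)[C@H](C)CO[Si](C)(C)C(C)(C)C | intermediate
32 | (3aR,4S,6R,7R,7aR)-6-ethenyl-6-methyl-3-methylidene-2-oxo-7-[3-(TBDPS-oxy)prop-1-en-2-yl]octahydro-1-benzofuran-4-yl (2R)-2-methyl-3-(TBS-oxy)propanoate | C=C[C@@]1(C)C[C@H](OC(=O)[C@H](C)CO[Si](C)(C)C(C)(C)C)[C@H]2C(=C)C(=O)O[C@@H]2[C@H]1C(=C)CO[Si](c1ccccc1)(c1ccccc1)C(C)(C)C | intermediate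
33 | (3aR,4S,6R,7R,7aR)-6-ethenyl-7-(3-hydroxyprop-1-en-2-yl)-6-methyl-3-methylidene-2-oxooctahydro-1-benzofuran-4-yl (2R)-3-hydroxy-2-methylpropanoate | C=C[C@@]1(C)C[C@H](OC(=O)[C@H](C)CO)[C@H]2C(=C)C(=O)O[C@@H]2[C@H]1C(=C)CO | target

Total step count: 22.
Longest linear sequence: 17 steps, from 6 to 33 (steps 4 to 18, then 21 and 22); steps 1 to 3 and 19 to 20 are side branches.

Steps most likely to fail

Step 17. Electron transfer to the electron-poor 2-(acetoxymethyl)enoate may compete with ketyl formation and strip the acetate before the ring closes, or the cyclised enolate may be protonated faster than it loses acetate. The fallback adds the methylene after the rings are made and sets out from aldehyde 19. A Wittig reaction with methyl (triphenylphosphoranylidene)acetate (toluene, rt) gives the (E)-enoate F1. PPTS in MeOH removes the TES group to give the alcohol F2, and DMP with pyridine gives the aldehyde F3. SmI2 in THF–MeOH at −78 °C, the classical aldehyde–enoate ketyl–olefin cyclisation, should give the trans hydroxy ester F4, which p-TsOH closes to the saturated trans lactone F5. Enolisation with LiN(i-Pr)2 and trapping with Eschenmoser's salt gives the aminomethyl lactone F6, methyl iodide converts it into the ammonium iodide F7, and NaHCO3 eliminates trimethylamine to give 27, where the route resumes.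

Step 8. The boron ligand may discriminate poorly between the enolate faces of this β,γ-unsaturated ester, or the rearrangement may be slow at the hindered alkene terminus. The fallback gives up facial control and separates. Ester 12 is enolised with KN(SiMe3)2 in toluene in the presence of Me3SiCl (−78 °C → rt) to the trimethylsilyl ketene acetal F8, with the propenyl group cis to O–Si. It rearranges through the same chair to the trimethylsilyl ester F9 of the wanted acid and the trimethylsilyl ester F10 of its (5S,10S) diastereomer. Dilute acid frees 15 and the diastereomeric acid F11; the two share the C5/C10 relationship and differ only relative to C8, so chromatography should separate them, and 15 re-enters at step 9.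

Step 13. Addition to the hindered α-silyloxy aldehyde may be slow, which leaves time for epimerisation at C8 or for loss of the aldehyde. The fallback replaces amine catalysis by a preformed nucleophile and sets out from aldehyde 19. Hydroalumination of methyl propiolate with (i-Bu)2AlH and N-methylmorpholine N-oxide (THF, 0 °C) gives the vinylalane F12, which should add to 19 at −78 °C to give the aluminium alkoxide F13; aqueous work-up releases 21, where the route resumes.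

Further compounds
F1 | step 17 | methyl (2E,4S,6R,7R)-6-ethenyl-6-methyl-4-(TBS-oxy)-7-[3-(TBDPS-oxy)prop-1-en-2-yl]-8-(TES-oxy)oct-2-enoate | C=C[C@@](C)(C[C@H](O[Si](C)(C)C(C)(C)C)/C=C/C(=O)OC)[C@@H](CO[Si](CC)(CC)CC)C(=C)CO[Si](c1ccccc1)(c1ccccc1)C(C)(C)C
F2 | step 17 | methyl (2E,4S,6R,7R)-6-ethenyl-8-hydroxy-6-methyl-4-(TBS-oxy)-7-[3-(TBDPS-oxy)prop-1-en-2-yl]oct-2-enoate | C=C[C@@](C)(C[C@H](O[Si](C)(C)C(C)(C)C)/C=C/C(=O)OC)[C@@H](CO)C(=C)CO[Si](c1ccccc1)(c1ccccc1)C(C)(C)C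
F3 | step 17 | methyl (2E,4S,6R,7R)-6-ethenyl-6-methyl-8-oxo-4-(TBS-oxy)-7-[3-(TBDPS-oxy)prop-1-en-2-yl]oct-2-enoate | C=C[C@@](C)(C[C@H](O[Si](C)(C)C(C)(C)C)/C=C/C(=O)OC)[C@@H](C=O)C(=C)CO[Si](c1ccccc1)(c1ccccc1)C(C)(C)C
F4 | step 17 | trans hydroxy ester: methyl 2-cyclohexylacetate with OH on C6 trans to the acetate side chain on C7, other centers as in 27 | C=C[C@@]1(C)C[C@H](O[Si](C)(C)C(C)(C)C)[C@@H](CC(=O)OC)[C@H](O)[C@H]1C(=C)CO[Si](c1ccccc1)(c1ccccc1)C(C)(C)C
F5 | step 17 | saturated trans lactone: 27 with CH2 at C11 in place of C11=C13 | C=C[C@@]1(C)C[C@H](O[Si](C)(C)C(C)(C)C)[C@H]2CC(=O)O[C@@H]2[C@H]1C(=C)CO[Si](c1ccccc1)(c1ccccc1)C(C)(C)C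
F6 | step 17 | aminomethyl lactone: F5 with CH2NMe2 on C11 | C=C[C@@]1(C)C[C@H](O[Si](C)(C)C(C)(C)C)[C@H]2C(CN(C)C)C(=O)O[C@@H]2[C@H]1C(=C)CO[Si](c1ccccc1)(c1ccccc1)C(C)(C)C
F7 | step 17 | ammonium iodide: F5 with CH2NMe3+ on C11, iodide salt | C=C[C@@]1(C)C[C@H](O[Si](C)(C)C(C)(C)C)[C@H]2C(C[N+](C)(C)C)C(=O)O[C@@H]2[C@H]1C(=C)CO[Si](c1ccccc1)(c1ccccc1)C(C)(C)C.[I-]
F8 | step 8 | trimethylsilyl ketene acetal of 12, propenyl group cis to O–Si | C=C(CO[Si](c1ccccc1)(c1ccccc1)C(C)(C)C)/C=C(\O[Si](C)(C)C)OC/C=C(\C)C[C@H](O[Si](C)(C)C(C)(C)C)COCc1ccc(OC)cc1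
F9 | step 8 | trimethylsilyl ester of acid 15 | C=C[C@@](C)(C[C@H](O[Si](C)(C)C(C)(C)C)COCc1ccc(OC)cc1)[C@@H](C(=O)O[Si](C)(C)C)C(=C)CO[Si](c1ccccc1)(c1ccccc1)C(C)(C)C
F10 | step 8 | trimethylsilyl ester of the (2S,3S,5S) diastereomer of 15 | C=C[C@](C)(C[C@H](O[Si](C)(C)C(C)(C)C)COCc1ccc(OC)cc1)[C@H](C(=O)O[Si](C)(C)C)C(=C)CO[Si](c1ccccc1)(c1ccccc1)C(C)(C)C
F11 | step 8 | (2S,3S,5S)-3-ethenyl-3-methyl-6-(PMB-oxy)-5-(TBS-oxy)-2-[3-(TBDPS-oxy)prop-1-en-2-yl]hexanoic acid | C=C[C@](C)(C[C@H](O[Si](C)(C)C(C)(C)C)COCc1ccc(OC)cc1)[C@H](C(=O)O)C(=C)CO[Si](c1ccccc1)(c1ccccc1)C(C)(C)C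
F12 | step 13 | [1-(methoxycarbonyl)ethenyl]bis(2-methylpropyl)alane | C=C(C(=O)OC)[Al](CC(C)C)CC(C)C
F13 | step 13 | diisobutylaluminium alkoxide of 21 | C=C[C@@](C)(C[C@H](O[Si](C)(C)C(C)(C)C)C(O[Al](CC(C)C)CC(C)C)C(=C)C(=O)OC)[C@@H](CO[Si](CC)(CC)CC)C(=C)CO[Si](c1ccccc1)(c1ccccc1)C(C)(C)C
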